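**Retrosynthetic overview**

1. Locants used in the text: naphthalene C1 (aryl ring C), C2 (benzyl ring D), C3 (OH), C4 (H), C4a, C5 (OMe), C6 (OH), C7 (OMe), C8 (H), C8a; ring A = C4a/C5–C8/C8a, ring B = C1–C4/C4a/C8a.
2. The strategy rests on ring A: oxygens on C5, C6 and C7, hydrogen on C8, fused to a ring B whose C4a is the only free carbon ortho to C8a. A 4-aryl-2,3-dimethoxycyclobutenone delivers exactly this (C=O becomes C5–O, the two methoxy carbons C6 and C7, the ring CH becomes C8).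
3. 23 ⇐ 22 (BCl3 removes the four benzyl groups and the doubly flanked C6 methyl) ⇐ 21 (O-methylation at C5) ⇐ 18 (4π opening, 6π closure). Ring A is formed last; rings B, C and D are bought as benzenes.
4. 18 ⇐ arylstannane 14 + 4-chloro-2,3-dimethoxycyclobutenone 17 (Stille coupling; 17 from dimethyl squarate 15).
5. 14 ⇐ benzaldehyde 8 with differentiated C–I and C–Br bonds: Suzuki coupling at C–I brings ring C, Grignard addition and ionic deoxygenation bring ring D, and Br→Li→Sn comes last.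

Key step: step 13

Remark: the target has no stereocentre and its hindered biaryl axis is unspecified, so 11, 16, 17, 18 and 20 are racemates and no atropisomer is assigned; compound names use systematic numbering.

**Route**

Step 1
Reactants: 1 4-bromo-3-methoxyphenol
Product: 2 4-(benzyloxy)-1-bromo-2-methoxybenzene
Conditions: BnBr, K2CO3, DMF, rt
Reagents that add atoms: benzyl bromide, BrCc1ccccc1
Why: Williamson ether synthesis on the only phenol should give the protected ring C bromide.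

Step 2
Reactants: 2 4-(benzyloxy)-1-bromo-2-methoxybenzene
Product: 3 2-[4-(benzyloxy)-2-methoxyphenyl]-4,4,5,5-tetramethyl-1,3,2-dioxaborolane
Conditions: B2pin2, PdCl2(dppf) (3 mol%), KOAc, dioxane, 90 °C
Reagents that add atoms: bis(pinacolato)diboron, CC1(C)OB(OC1(C)C)B1OC(C)(C)C(C)(C)O1
Why: Miyaura borylation of an aryl bromide should give the ring C boronate without any organolithium step.

Step 3
Reactants: 4 4-bromocatechol
Product: 5 1,2-bis(benzyloxy)-4-bromobenzene
Conditions: BnBr (2.2 equiv), K2CO3, DMF, 60 °C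
Reagents that add atoms: benzyl bromide, BrCc1ccccc1
Why: Double Williamson ether synthesis should protect both catechol hydroxyls of ring D.

Step 4
Reactants: 6 2-fluoro-6-iodobenzaldehyde
Product: 7 2-(benzyloxy)-6-iodobenzaldehyde
Conditions: BnOH, Cs2CO3, DMF, 60 °C
Reagents that add atoms: benzyl alcohol, OCc1ccccc1
Why: Nucleophilic aromatic substitution: the fluoride ortho to the formyl group is activated for addition–elimination, while the iodide should not be displaced.

Step 5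
Reactants: 7 2-(benzyloxy)-6-iodobenzaldehyde
Product: 8 6-(benzyloxy)-3-bromo-2-iodobenzaldehyde
Conditions: NBS, DMF, rt
Reagents that add atoms: N-bromosuccinimide, O=C1CCC(=O)N1Br
Why: Electrophilic aromatic bromination should go para to the benzyloxy group and meta to the formyl group, as with other 2-alkoxybenzaldehydes, which places bromine on the future C8a.

Step 6
Reactants: 8 6-(benzyloxy)-3-bromo-2-iodobenzaldehyde; 3 2-[4-(benzyloxy)-2-methoxyphenyl]-4,4,5,5-tetramethyl-1,3,2-dioxaborolane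
Product: 9 3,4'-bis(benzyloxy)-6-bromo-2'-methoxy-[1,1'-biphenyl]-2-carbaldehyde
Conditions: Pd(PPh3)4 (5 mol%), K3PO4, dioxane/H2O 4:1, 85 °C
Reagents that add atoms: none
Why: Suzuki–Miyaura coupling: oxidative addition into the C–I bond ortho to the formyl group is much faster than into the C–Br bond, so ring C should enter only at the future C1 and the bromide should be kept.

Step 7
Reactants: 9 3,4'-bis(benzyloxy)-6-bromo-2'-methoxy-[1,1'-biphenyl]-2-carbaldehyde; 5 1,2-bis(benzyloxy)-4-bromobenzene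
Product: 11 [3,4-bis(benzyloxy)phenyl][3,4'-bis(benzyloxy)-6-bromo-2'-methoxy-[1,1'-biphenyl]-2-yl]methanol (racemic), via arylmagnesium bromide 10 (not isolated)
Conditions: 5, Mg, I2 (cat.), THF, 40 °C; then 9, THF, 0 °C to rt; aqueous work-up
Reagents that add atoms: none
Why: Grignard addition to the aldehyde; an arylmagnesium halide does not exchange with the aryl bromide of 9, and the new carbinol centre is formed without control because step 8 removes it.

Step 8
Reactants: 11 [3,4-bis(benzyloxy)phenyl][3,4'-bis(benzyloxy)-6-bromo-2'-methoxy-[1,1'-biphenyl]-2-yl]methanol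
Product: 12 3,4'-bis(benzyloxy)-2-[3,4-bis(benzyloxy)benzyl]-6-bromo-2'-methoxy-1,1'-biphenyl
Conditions: Et3SiH (3 equiv), TFA, CH2Cl2, 0 °C
Reagents that add atoms: none
Why: Ionic hydrogenation: TFA ionises the doubly benzylic alcohol to a cation stabilised by the para benzyloxy group of ring D, and Et3SiH should deliver hydride before the cation attacks an arene, while the benzyl ethers tolerate brief TFA at 0 °C.

Step 9
Reactants: 12 3,4'-bis(benzyloxy)-2-[3,4-bis(benzyloxy)benzyl]-6-bromo-2'-methoxy-1,1'-biphenyl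
Product: 14 {3,4'-bis(benzyloxy)-2-[3,4-bis(benzyloxy)benzyl]-2'-methoxy-[1,1'-biphenyl]-6-yl}trimethylstannane, via aryllithium 13 (not isolated)
Conditions: t-BuLi (2.05 equiv), THF, −78 °C; then Me3SnCl, −78 °C to rt
Reagents that add atoms: chlorotrimethylstannane, C[Sn](C)(C)Cl
Why: Bromine–lithium exchange is faster than deprotonation of the benzyl ethers at −78 °C, and trapping the aryllithium with the tin chloride should give the Stille partner.

Step 10
Reactants: 15 dimethyl squarate (3,4-dimethoxycyclobut-3-ene-1,2-dione)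
Product: 16 4-hydroxy-2,3-dimethoxycyclobut-2-en-1-one (racemic)
Conditions: LiAlH(OtBu)3 (1.1 equiv), THF, −78 °C; aqueous Rochelle salt work-up at 0 °C
Reagents that add atoms: none
Why: 1,2-Reduction of one squarate carbonyl by the bulky, mild hydride should stop at the hydroxy ketone, and the neutral work-up avoids acid-induced loss of methanol to the semisquarate.

Step 11
Reactants: 16 4-hydroxy-2,3-dimethoxycyclobut-2-en-1-one
Product: 17 4-chloro-2,3-dimethoxycyclobut-2-en-1-one (racemic)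
Conditions: 1-chloro-N,N,2-trimethylprop-1-en-1-amine (1.1 equiv), CH2Cl2, 0 °C; concentrated and used at once
Reagents that add atoms: 1-chloro-N,N,2-trimethylprop-1-en-1-amine, CC(C)=C(Cl)N(C)C
Why: Deoxychlorination through an alkoxyiminium chloride under neutral conditions, so that no acid is present to ionise the allylic C4–O or C4–Cl bond.

Step 12
Reactants: 14 {3,4'-bis(benzyloxy)-2-[3,4-bis(benzyloxy)benzyl]-2'-methoxy-[1,1'-biphenyl]-6-yl}trimethylstannane; 17 4-chloro-2,3-dimethoxycyclobut-2-en-1-one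
Product: 18 4-{3,4'-bis(benzyloxy)-2-[3,4-bis(benzyloxy)benzyl]-2'-methoxy-[1,1'-biphenyl]-6-yl}-2,3-dimethoxycyclobut-2-en-1-one (racemic)
Conditions: PdCl2(PhCN)2 (5 mol%), P(2-furyl)3 (10 mol%), dioxane, 50 °C
Reagents that add atoms: none
Why: Stille coupling of a 4-chlorocyclobutenone: zerovalent palladium adds to the allylic C–Cl bond to give an oxocyclobutenyl palladium chloride, and transmetalation with the arylstannane followed by reductive elimination at the unsubstituted terminus C4 should give the 4-aryl compound, which does not yet ring-open at 50 °C.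

Step 13
Reactants: 18 4-{3,4'-bis(benzyloxy)-2-[3,4-bis(benzyloxy)benzyl]-2'-methoxy-[1,1'-biphenyl]-6-yl}-2,3-dimethoxycyclobut-2-en-1-one
Product: 21 7-(benzyloxy)-5-[4-(benzyloxy)-2-methoxyphenyl]-6-[3,4-bis(benzyloxy)benzyl]-2,3-dimethoxynaphthalen-1-ol, via dienylketene 19 (not isolated), via cyclohexadienone 20 (not isolated)
Conditions: toluene (0.02 M, degassed), 110 °C, argon
Reagents that add atoms: none
Why: Heating should open the cyclobutenone by a reversible conrotatory 4π electrocyclic reaction to dienylketenes, and the isomer with the aryl group cis to the ketene carbon (19) should close by a thermally allowed disrotatory 6π electrocyclisation that uses the C8a=C4a bond of ring B, forming the C4a–C5 bond and dienone 20, which enolises to naphthol 21. The closest known reaction type is the thermal benzannulation of 4-aryl-2-cyclobutenones to 1-naphthols. Ring A is the one ring closed, by 6π electrocyclisation with the ketene carbon bonding to C4a. No stereocentre is created, since the sp3 carbon of 20 is lost on enolisation. The step needs site selectivity on ring B and a productive ketene geometry: the other ortho carbon (C1) already carries ring C, so only C4a is open, and the unproductive ketene with the aryl group turned outward should return to 18 by ring closure until it drains through 19. The ketene oxygen becomes the C5 hydroxyl, the two methoxy carbons become C6 and C7, and the former ring CH becomes C8.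

Step 14
Reactants: 21 7-(benzyloxy)-5-[4-(benzyloxy)-2-methoxyphenyl]-6-[3,4-bis(benzyloxy)benzyl]-2,3-dimethoxynaphthalen-1-ol
Product: 22 7-(benzyloxy)-5-[4-(benzyloxy)-2-methoxyphenyl]-6-[3,4-bis(benzyloxy)benzyl]-1,2,3-trimethoxynaphthalene
Conditions: MeI, K2CO3, DMF, rt, argon
Reagents that add atoms: iodomethane, CI
Why: Williamson O-methylation of the only free hydroxyl (C5) should give the 5,6,7-trimethoxy array.

Step 15
Reactants: 22 7-(benzyloxy)-5-[4-(benzyloxy)-2-methoxyphenyl]-6-[3,4-bis(benzyloxy)benzyl]-1,2,3-trimethoxynaphthalene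
Product: 23 6-[(3,4-dihydroxyphenyl)methyl]-5-(4-hydroxy-2-methoxyphenyl)-1,3-dimethoxynaphthalene-2,7-diol (CNP0000244.0)
Conditions: BCl3 (10 equiv), C6HMe5 (8 equiv), CH2Cl2, −78 °C to 0 °C; MeOH then H2O, argon
Reagents that add atoms: none
Why: Lewis-acid ether cleavage: BCl3 with pentamethylbenzene as a non-basic cation scavenger should cleave the four aryl benzyl ethers at low temperature and, on warming, the most hindered methyl ether, the C6 methoxy that two methoxy neighbours force out of the ring plane, whereas the C5 methoxy has only one oxygen neighbour and the C7 and ring C methoxy groups lie in plane.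

**Compound list**

1 | 4-bromo-3-methoxyphenol | COc1cc(O)ccc1Br | starting material
2 | 4-(benzyloxy)-1-bromo-2-methoxybenzene | COc1cc(OCc2ccccc2)ccc1Br | intermediate
3 | 2-[4-(benzyloxy)-2-methoxyphenyl]-4,4,5,5-tetramethyl-1,3,2-dioxaborolane | COc1cc(OCc2ccccc2)ccc1B1OC(C)(C)C(C)(C)O1 | intermediate
4 | 4-bromocatechol | Oc1ccc(Br)cc1O | starting material
5 | 1,2-bis(benzyloxy)-4-bromobenzene | Brc1ccc(OCc2ccccc2)c(OCc2ccccc2)c1 | intermediate
6 | 2-fluoro-6-iodobenzaldehyde | O=Cc1c(F)cccc1I | starting material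
7 | 2-(benzyloxy)-6-iodobenzaldehyde | O=Cc1c(I)cccc1OCc1ccccc1 | intermediate
8 | 6-(benzyloxy)-3-bromo-2-iodobenzaldehyde | O=Cc1c(I)c(Br)ccc1OCc1ccccc1 | intermediate
9 | 3,4'-bis(benzyloxy)-6-bromo-2'-methoxy-[1,1'-biphenyl]-2-carbaldehyde | O=Cc1c(OCc2ccccc2)ccc(Br)c1-c1ccc(OCc2ccccc2)cc1OC | intermediate
10 | [3,4-bis(benzyloxy)phenyl]magnesium bromide | Br[Mg]c1ccc(OCc2ccccc2)c(OCc2ccccc2)c1 | intermediate (not isolated)
11 | [3,4-bis(benzyloxy)phenyl][3,4'-bis(benzyloxy)-6-bromo-2'-methoxy-[1,1'-biphenyl]-2-yl]methanol (racemic) | OC(c1ccc(OCc2ccccc2)c(OCc2ccccc2)c1)c1c(OCc2ccccc2)ccc(Br)c1-c1ccc(OCc2ccccc2)cc1OC | intermediate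
12 | 3,4'-bis(benzyloxy)-2-[3,4-bis(benzyloxy)benzyl]-6-bromo-2'-methoxy-1,1'-biphenyl | Brc1ccc(OCc2ccccc2)c(Cc2ccc(OCc3ccccc3)c(OCc3ccccc3)c2)c1-c1ccc(OCc2ccccc2)cc1OC | intermediate
13 | {3,4'-bis(benzyloxy)-2-[3,4-bis(benzyloxy)benzyl]-2'-methoxy-[1,1'-biphenyl]-6-yl}lithium | [Li]c1ccc(OCc2ccccc2)c(Cc2ccc(OCc3ccccc3)c(OCc3ccccc3)c2)c1-c1ccc(OCc2ccccc2)cc1OC | intermediate (not isolated)
14 | {3,4'-bis(benzyloxy)-2-[3,4-bis(benzyloxy)benzyl]-2'-methoxy-[1,1'-biphenyl]-6-yl}trimethylstannane | C[Sn](C)(C)c1ccc(OCc2ccccc2)c(Cc2ccc(OCc3ccccc3)c(OCc3ccccc3)c2)c1-c1ccc(OCc2ccccc2)cc1OC | intermediate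
15 | dimethyl squarate (3,4-dimethoxycyclobut-3-ene-1,2-dione) | COC1=C(OC)C(=O)C1=O | starting material
16 | 4-hydroxy-2,3-dimethoxycyclobut-2-en-1-one (racemic) | COC1=C(OC)C(=O)C1O | intermediate
17 | 4-chloro-2,3-dimethoxycyclobut-2-en-1-one (racemic) | COC1=C(OC)C(=O)C1Cl | intermediate
18 | 4-{3,4'-bis(benzyloxy)-2-[3,4-bis(benzyloxy)benzyl]-2'-methoxy-[1,1'-biphenyl]-6-yl}-2,3-dimethoxycyclobut-2-en-1-one (racemic) | COC1=C(OC)C(=O)C1c1ccc(OCc2ccccc2)c(Cc2ccc(OCc3ccccc3)c(OCc3ccccc3)c2)c1-c1ccc(OCc2ccccc2)cc1OC | intermediate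
19 | (3E)-4-{3,4'-bis(benzyloxy)-2-[3,4-bis(benzyloxy)benzyl]-2'-methoxy-[1,1'-biphenyl]-6-yl}-2,3-dimethoxybuta-1,3-dien-1-one (aryl cis to the ketene carbon) | O=C=C(OC)/C(OC)=C\c1ccc(OCc2ccccc2)c(Cc2ccc(OCc3ccccc3)c(OCc3ccccc3)c2)c1-c1ccc(OCc2ccccc2)cc1OC | intermediate (not isolated)
20 | 7-(benzyloxy)-5-[4-(benzyloxy)-2-methoxyphenyl]-6-[3,4-bis(benzyloxy)benzyl]-2,3-dimethoxynaphthalen-1(8aH)-one (racemic) | COC1=C(OC)C(=O)C2C=C(OCc3ccccc3)C(Cc3ccc(OCc4ccccc4)c(OCc4ccccc4)c3)=C(c3ccc(OCc4ccccc4)cc3OC)C2=C1 | intermediate (not isolated)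
21 | 7-(benzyloxy)-5-[4-(benzyloxy)-2-methoxyphenyl]-6-[3,4-bis(benzyloxy)benzyl]-2,3-dimethoxynaphthalen-1-ol | COc1cc2c(-c3ccc(OCc4ccccc4)cc3OC)c(Cc3ccc(OCc4ccccc4)c(OCc4ccccc4)c3)c(OCc3ccccc3)cc2c(O)c1OC | intermediate
22 | 7-(benzyloxy)-5-[4-(benzyloxy)-2-methoxyphenyl]-6-[3,4-bis(benzyloxy)benzyl]-1,2,3-trimethoxynaphthalene | COc1cc2c(-c3ccc(OCc4ccccc4)cc3OC)c(Cc3ccc(OCc4ccccc4)c(OCc4ccccc4)c3)c(OCc3ccccc3)cc2c(OC)c1OC | intermediate
23 | 6-[(3,4-dihydroxyphenyl)methyl]-5-(4-hydroxy-2-methoxyphenyl)-1,3-dimethoxynaphthalene-2,7-diol | COc1cc(O)ccc1-c1c(Cc2ccc(O)c(O)c2)c(O)cc2c(OC)c(O)c(OC)cc12 | target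

**Counts and risks**

Total step count: 15. Longest linear sequence: 10 steps (6 → 7 → 8 → 9 → 11 → 12 → 14 → 18 → 21 → 22 → 23; steps 4–9 and 12–15).

Steps most likely to fail:

Step 12 (Stille coupling). Chloride 17 may ionise at C4 and lose a methyl group to the semisquarate before oxidative addition. Traces of HCl may protodestannylate the electron-rich stannane, and transmetalation next to the ortho aryl ring may be slow. The fallback sets out from 12 and 16 and comes back at 18; it swaps the labile chloride for a carbonate that should not ionise without palladium, and tin for boron. 12 would be lithiated as in step 9 and quenched with 2-isopropoxy-4,4,5,5-tetramethyl-1,3,2-dioxaborolane to give the pinacol boronate 2-{3,4'-bis(benzyloxy)-2-[3,4-bis(benzyloxy)benzyl]-2'-methoxy-[1,1'-biphenyl]-6-yl}-4,4,5,5-tetramethyl-1,3,2-dioxaborolane F1. 16 would be acylated with methyl chloroformate and pyridine (CH2Cl2, 0 °C) to 2,3-dimethoxy-4-oxocyclobut-2-en-1-yl methyl carbonate F2. F1 and F2 would then be joined by a base-free Tsuji–Trost-type allyl–aryl Suzuki–Miyaura coupling (Pd2(dba)3, PPh3, THF, 50 °C), in which the methoxide released on decarboxylation activates the boronate, to give 18.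

Step 13 (key step). The reversible ring opening may favour the ketene with the aryl group turned outward so strongly that ketene dimerisation or capture by traces of water outruns the 6π closure. The fallback sets out from 12 and 15 and comes back at 22; it puts an alkoxy group on C4 of the cyclobutenone, which rotates outward and so forces the aryl group cis to the ketene, and removes the extra oxygen afterwards.
- 12 would be lithiated (t-BuLi, THF, −78 °C) and added to dimethyl squarate 15 to give 4-{3,4'-bis(benzyloxy)-2-[3,4-bis(benzyloxy)benzyl]-2'-methoxy-[1,1'-biphenyl]-6-yl}-4-hydroxy-2,3-dimethoxycyclobut-2-en-1-one F3.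
- MOMCl and iPr2NEt would give its methoxymethyl ether F4.
- Heating in toluene at 110 °C should give 7-(benzyloxy)-5-[4-(benzyloxy)-2-methoxyphenyl]-6-[3,4-bis(benzyloxy)benzyl]-2,3-dimethoxy-4-(methoxymethoxy)naphthalen-1-ol F5.
- MeI and K2CO3 would give 7-(benzyloxy)-5-[4-(benzyloxy)-2-methoxyphenyl]-6-[3,4-bis(benzyloxy)benzyl]-1,2,3-trimethoxy-4-(methoxymethoxy)naphthalene F6.
- HCl in MeOH would free the C8 phenol 6-(benzyloxy)-8-[4-(benzyloxy)-2-methoxyphenyl]-7-[3,4-bis(benzyloxy)benzyl]-2,3,4-trimethoxynaphthalen-1-ol F7.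
- Tf2O and pyridine would give 6-(benzyloxy)-8-[4-(benzyloxy)-2-methoxyphenyl]-7-[3,4-bis(benzyloxy)benzyl]-2,3,4-trimethoxynaphthalen-1-yl trifluoromethanesulfonate F8.
- Reduction of the C8–O bond (Pd(OAc)2, dppf, HCO2H, Et3N, DMF, 80 °C) would deliver 22.

Step 15 (final deprotection). Site control between the two out-of-plane methyl ethers (C5 and C6) may be lost, demethylation may continue next to the new borate, or benzyl cations may alkylate the liberated phenol rings. The fallback sets out from 22 and comes back at 23; it removes the benzyl groups without cations and does the Lewis-acid cleavage on an ester-protected, chromatographable substrate.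
- Hydrogenolysis (H2, Pd on carbon (Pd/C), EtOAc/MeOH) would give 3-[(3,4-dihydroxyphenyl)methyl]-4-(4-hydroxy-2-methoxyphenyl)-6,7,8-trimethoxynaphthalen-2-ol F9.
- Ac2O and pyridine would give the tetraacetate 4-{[3-acetoxy-1-(4-acetoxy-2-methoxyphenyl)-5,6,7-trimethoxynaphthalen-2-yl]methyl}-1,2-phenylene diacetate F10.
- BCl3 (CH2Cl2, −20 °C to 0 °C) should cleave only the C6 methyl ether to give 4-{[3-acetoxy-1-(4-acetoxy-2-methoxyphenyl)-6-hydroxy-5,7-dimethoxynaphthalen-2-yl]methyl}-1,2-phenylene diacetate F11, from which any regioisomer can be separated.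
- Acidic methanolysis (HCl, MeOH, rt, argon) would give 23.

**Further compounds**

F1 | step 12 | 2-{3,4'-bis(benzyloxy)-2-[3,4-bis(benzyloxy)benzyl]-2'-methoxy-[1,1'-biphenyl]-6-yl}-4,4,5,5-tetramethyl-1,3,2-dioxaborolane | CC1(C)OB(OC1(C)C)c1ccc(OCc2ccccc2)c(Cc2ccc(OCc3ccccc3)c(OCc3ccccc3)c2)c1-c1ccc(OCc2ccccc2)cc1OC
F2 | step 12 | 2,3-dimethoxy-4-oxocyclobut-2-en-1-yl methyl carbonate (racemic) | COC(=O)OC1C(OC)=C(OC)C1=O
F3 | step 13 | 4-{3,4'-bis(benzyloxy)-2-[3,4-bis(benzyloxy)benzyl]-2'-methoxy-[1,1'-biphenyl]-6-yl}-4-hydroxy-2,3-dimethoxycyclobut-2-en-1-one (racemic) | COC1=C(OC)C(=O)C1(O)c1ccc(OCc2ccccc2)c(Cc2ccc(OCc3ccccc3)c(OCc3ccccc3)c2)c1-c1ccc(OCc2ccccc2)cc1OC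
F4 | step 13 | 4-{3,4'-bis(benzyloxy)-2-[3,4-bis(benzyloxy)benzyl]-2'-methoxy-[1,1'-biphenyl]-6-yl}-2,3-dimethoxy-4-(methoxymethoxy)cyclobut-2-en-1-one (racemic) | COCOC1(C(=O)C(OC)=C1OC)c1ccc(OCc2ccccc2)c(Cc2ccc(OCc3ccccc3)c(OCc3ccccc3)c2)c1-c1ccc(OCc2ccccc2)cc1OC
F5 | step 13 | 7-(benzyloxy)-5-[4-(benzyloxy)-2-methoxyphenyl]-6-[3,4-bis(benzyloxy)benzyl]-2,3-dimethoxy-4-(methoxymethoxy)naphthalen-1-ol | COCOc1c(OC)c(OC)c(O)c2cc(OCc3ccccc3)c(Cc3ccc(OCc4ccccc4)c(OCc4ccccc4)c3)c(-c3ccc(OCc4ccccc4)cc3OC)c12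
F6 | step 13 | 7-(benzyloxy)-5-[4-(benzyloxy)-2-methoxyphenyl]-6-[3,4-bis(benzyloxy)benzyl]-1,2,3-trimethoxy-4-(methoxymethoxy)naphthalene | COCOc1c(OC)c(OC)c(OC)c2cc(OCc3ccccc3)c(Cc3ccc(OCc4ccccc4)c(OCc4ccccc4)c3)c(-c3ccc(OCc4ccccc4)cc3OC)c12
F7 | step 13 | 6-(benzyloxy)-8-[4-(benzyloxy)-2-methoxyphenyl]-7-[3,4-bis(benzyloxy)benzyl]-2,3,4-trimethoxynaphthalen-1-ol | Oc1c(OC)c(OC)c(OC)c2cc(OCc3ccccc3)c(Cc3ccc(OCc4ccccc4)c(OCc4ccccc4)c3)c(-c3ccc(OCc4ccccc4)cc3OC)c12
F8 | step 13 | 6-(benzyloxy)-8-[4-(benzyloxy)-2-methoxyphenyl]-7-[3,4-bis(benzyloxy)benzyl]-2,3,4-trimethoxynaphthalen-1-yl trifluoromethanesulfonate | O=S(=O)(Oc1c(OC)c(OC)c(OC)c2cc(OCc3ccccc3)c(Cc3ccc(OCc4ccccc4)c(OCc4ccccc4)c3)c(-c3ccc(OCc4ccccc4)cc3OC)c12)C(F)(F)F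
F9 | step 15 | 3-[(3,4-dihydroxyphenyl)methyl]-4-(4-hydroxy-2-methoxyphenyl)-6,7,8-trimethoxynaphthalen-2-ol | COc1cc(O)ccc1-c1c(Cc2ccc(O)c(O)c2)c(O)cc2c(OC)c(OC)c(OC)cc12
F10 | step 15 | 4-{[3-acetoxy-1-(4-acetoxy-2-methoxyphenyl)-5,6,7-trimethoxynaphthalen-2-yl]methyl}-1,2-phenylene diacetate | COc1cc(OC(C)=O)ccc1-c1c(Cc2ccc(OC(C)=O)c(OC(C)=O)c2)c(OC(C)=O)cc2c(OC)c(OC)c(OC)cc12
F11 | step 15 | 4-{[3-acetoxy-1-(4-acetoxy-2-methoxyphenyl)-6-hydroxy-5,7-dimethoxynaphthalen-2-yl]methyl}-1,2-phenylene diacetate | COc1cc(OC(C)=O)ccc1-c1c(Cc2ccc(OC(C)=O)c(OC(C)=O)c2)c(OC(C)=O)cc2c(OC)c(O)c(OC)cc12
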